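**Plan**

- Retrosynthesis: remove the two O-benzyl groups of a protected catechol; cut the exocyclic bond from C3 to the catechol benzylic CH2 (lactone enolate plus benzylic bromide); open the lactone C5–O bond and raise C5 to the acid level, which leads to a 2-substituted succinic anhydride; cut C2–C3 and C4–C5, leaving two CO and a terminal epoxide.
- Enabling feature: in the butyrolactone ring, C3–C4 is a CH2–CH pair with the veratryl CH2 on C4, flanked by the one-carbon units C2 and C5. This is the carbon pair of methyl eugenol oxide with one CO on each side.
- Forward order: methyl eugenol, racemic epoxide, resolved (S)-epoxide, five-membered anhydride ring by double carbonylation, half-ester, gamma-lactone ring by acid reduction and lactonisation, benzylation at C3, hydrogenolysis.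
- Stereochemistry: C4 comes from the kinetically resolved epoxide and is inverted stereospecifically in the second carbonylation (S to R). C3 is set trans to C4 in the enolate alkylation.

Key step: step 3

Assumption: the (S,S)-configured cobalt salen acetate is taken to hydrolyse the (R)-epoxide faster, the sense known for simple 2-alkyl- and 2-benzyloxiranes; if the sense were opposite for this substrate, the (R,R)-complex would be used.

Abbreviations: salen = N,N'-bis(3,5-di-tert-butylsalicylidene)-1,2-cyclohexanediaminate; ClTPP = meso-tetrakis(4-chlorophenyl)porphyrinate; salph = N,N'-o-phenylenebis(3,5-di-tert-butylsalicylideneiminate).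

**Route**

Step 1
Reactants: 1 methyl eugenol (4-allyl-1,2-dimethoxybenzene)
Product: 2 racemic 2-(3,4-dimethoxybenzyl)oxirane
Conditions: mCPBA, CH2Cl2, 0 °C to rt
Reagents that add atoms: mCPBA, OOC(=O)c1cccc(Cl)c1
Why: Prilezhaev epoxidation of the isolated terminal alkene by the peracid should leave the veratryl ring untouched; the product is racemic and the stereocentre is fixed in step 2.

Step 2
Reactants: 2 racemic 2-(3,4-dimethoxybenzyl)oxirane
Product: 3 (S)-2-(3,4-dimethoxybenzyl)oxirane
Conditions: (S,S)-(salen)Co(OAc) (0.5 mol%), H2O (0.55 equiv), THF, 0 °C to rt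
Reagents that add atoms: none
Why: In the Jacobsen hydrolytic kinetic resolution the chiral acetate complex of trivalent cobalt delivers water to the terminal carbon of the (R)-epoxide much faster than to its mirror image, so the (S)-epoxide should be recovered in high enantiomeric purity and separated from the polar diol.

Step 3
Reactants: 3 (S)-2-(3,4-dimethoxybenzyl)oxirane; 4 carbon monoxide (two molecules taken up)
Product: 6 (R)-3-(3,4-dimethoxybenzyl)dihydrofuran-2,5-dione, via beta-lactone 5 (not isolated)
Conditions: CO (60 bar), [(ClTPP)Al(THF)2][Co(CO)4] (2 mol%), 1,4-dioxane, 90 °C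
Reagents that add atoms: none
Why: The aluminium porphyrin cation binds the epoxide oxygen and the Co(CO)4 anion opens it by SN2 at the unsubstituted CH2; CO insertion gives an acylcobalt that the aluminium alkoxide captures in a 4-exo-trig closure, releasing beta-lactone 5 with the C–O stereocentre untouched. Once the epoxide is consumed the same ion pair activates 5, the cobaltate displaces the carboxylate at the secondary alkyl C–O carbon with inversion, a second CO inserts, and the aluminium carboxylate attacks the acylcobalt in a 5-exo-trig closure that forms the anhydride ring and returns the catalyst. The closest known reaction is the one-pot Lewis acid/tetracarbonylcobaltate double ring-expansion carbonylation of terminal epoxides to succinic anhydrides, which transfers the configuration of enantiopure alkyl epoxides with net inversion. The one C–C bond made at a stereocentre (C4–C5 of the target) is therefore controlled by the epoxide centre of 3, (S) becoming (R). The step needs opening at CH2 before CH, carbonylation rather than Lewis-acid isomerisation to the arylacetone, and a pure SN2 path in the second cycle; these should be secured by the steric bias of a monosubstituted epoxide, by high CO pressure in a donor solvent, and by the stereocentre being homobenzylic rather than benzylic, so that no stabilised cation can form.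

Step 4
Reactants: 6 (R)-3-(3,4-dimethoxybenzyl)dihydrofuran-2,5-dione
Product: 7 (R)-2-(3,4-dimethoxybenzyl)-4-methoxy-4-oxobutanoic acid
Conditions: MeOH, DMAP (10 mol%), CH2Cl2, −20 °C to rt
Reagents that add atoms: methanol, CO
Why: In this DMAP-catalysed alcoholysis of a cyclic anhydride, methanol should attack the carbonyl flanked by the unsubstituted CH2, which is less hindered than the one next to the benzyl-bearing stereocentre, and the mild conditions should leave that centre untouched.

Step 5
Reactants: 7 (R)-2-(3,4-dimethoxybenzyl)-4-methoxy-4-oxobutanoic acid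
Product: 9 (R)-4-(3,4-dimethoxybenzyl)dihydrofuran-2(3H)-one, via hydroxy ester 8 (not isolated)
Conditions: BH3·SMe2, THF, 0 °C to rt; H2O quench; then TsOH·H2O (cat.), toluene, 60 °C
Reagents that add atoms: none
Why: Borane reduces the free carboxylic acid through its acyloxyborane far faster than the methyl ester (chemoselective acid reduction), and the gamma-hydroxy ester should then lactonise under acid catalysis (5-exo-trig) with loss of methanol; the stereocentre is not involved.

Step 6
Reactants: 10 3,4-bis(benzyloxy)benzyl alcohol
Product: 11 3,4-bis(benzyloxy)benzyl bromide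
Conditions: PBr3 (0.4 equiv), Et2O, 0 °C
Reagents that add atoms: phosphorus tribromide, BrP(Br)Br
Why: Bromination of a benzylic alcohol with PBr3 through the phosphite ester (SN2) should be fast for this electron-rich benzyl system at 0 °C and compatible with the aryl benzyl ethers; the bromide is used freshly prepared.

Step 7
Reactants: 9 (R)-4-(3,4-dimethoxybenzyl)dihydrofuran-2(3H)-one; 11 3,4-bis(benzyloxy)benzyl bromide
Product: 13 (3R,4R)-3-[3,4-bis(benzyloxy)benzyl]-4-(3,4-dimethoxybenzyl)dihydrofuran-2(3H)-one, via lithium enolate 12 (not isolated)
Conditions: LiN(SiMe3)2, THF, −78 °C; then 11, DMPU, −78 to −30 °C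
Reagents that add atoms: none
Why: In this SN2 alkylation of a gamma-butyrolactone lithium enolate, the benzylic bromide should approach the enolate face opposite the C4 veratrylmethyl group, so the new C3 stereocentre forms trans to C4 (3R,4R), as is usual for beta-substituted butyrolactones.

Step 8
Reactants: 13 (3R,4R)-3-[3,4-bis(benzyloxy)benzyl]-4-(3,4-dimethoxybenzyl)dihydrofuran-2(3H)-one
Product: 14 3'-O-demethylarctigenin, (3R,4R)-3-(3,4-dihydroxybenzyl)-4-(3,4-dimethoxybenzyl)dihydrofuran-2(3H)-one
Conditions: H2 (1 atm), Pd/C, EtOAc/MeOH, rt
Reagents that add atoms: none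
Why: Heterogeneous hydrogenolysis of the two aryl benzyl ethers over Pd/C should liberate the catechol without touching the lactone, the methyl ethers or the two stereocentres.

**Compound list**

1 | methyl eugenol (4-allyl-1,2-dimethoxybenzene) | C=CCc1ccc(OC)c(OC)c1 | starting material
2 | racemic 2-(3,4-dimethoxybenzyl)oxirane | COc1ccc(CC2CO2)cc1OC | intermediate
3 | (S)-2-(3,4-dimethoxybenzyl)oxirane | COc1ccc(C[C@H]2CO2)cc1OC | intermediate
4 | carbon monoxide | [C-]#[O+] | starting material
5 | (S)-4-(3,4-dimethoxybenzyl)oxetan-2-one (beta-lactone) | COc1ccc(C[C@H]2CC(=O)O2)cc1OC | intermediate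
6 | (R)-3-(3,4-dimethoxybenzyl)dihydrofuran-2,5-dione | O=C1OC(=O)[C@H](Cc2ccc(OC)c(OC)c2)C1 | intermediate
7 | (R)-2-(3,4-dimethoxybenzyl)-4-methoxy-4-oxobutanoic acid | OC(=O)[C@H](Cc1ccc(OC)c(OC)c1)CC(=O)OC | intermediate
8 | methyl (R)-4-(3,4-dimethoxyphenyl)-3-(hydroxymethyl)butanoate (hydroxy ester) | OC[C@H](Cc1ccc(OC)c(OC)c1)CC(=O)OC | intermediate
9 | (R)-4-(3,4-dimethoxybenzyl)dihydrofuran-2(3H)-one | COc1ccc(C[C@H]2COC(=O)C2)cc1OC | intermediate
10 | 3,4-bis(benzyloxy)benzyl alcohol | OCc1ccc(OCc2ccccc2)c(OCc2ccccc2)c1 | starting material
11 | 3,4-bis(benzyloxy)benzyl bromide | BrCc1ccc(OCc2ccccc2)c(OCc2ccccc2)c1 | intermediate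
12 | lithium enolate of 9 (lithium (R)-4-(3,4-dimethoxybenzyl)-4,5-dihydrofuran-2-olate) | COc1ccc(C[C@H]2COC(O[Li])=C2)cc1OC | intermediate
13 | (3R,4R)-3-[3,4-bis(benzyloxy)benzyl]-4-(3,4-dimethoxybenzyl)dihydrofuran-2(3H)-one | COc1ccc(C[C@H]2COC(=O)[C@@H]2Cc2ccc(OCc3ccccc3)c(OCc3ccccc3)c2)cc1OC | intermediate
14 | 3'-O-demethylarctigenin, (3R,4R)-3-(3,4-dihydroxybenzyl)-4-(3,4-dimethoxybenzyl)dihydrofuran-2(3H)-one | COc1ccc(C[C@H]2COC(=O)[C@@H]2Cc2ccc(O)c(O)c2)cc1OC | target

**Step count**

Total steps: 8. Longest linear sequence: 7 (steps 1, 2, 3, 4, 5, 7, 8); step 6 is a one-step side branch.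

**Steps most likely to fail**

Step 3. The activated epoxide may undergo a Lewis-acid-induced hydride shift (Meinwald rearrangement) to the arylacetone in competition with the first carbonylation. The sequence may also stall after the first CO uptake, because the donor solvent that favours epoxide carbonylation slows opening of the lactone. The fallback sets out from 3 and returns at 6, and runs the two carbonylations as separate operations, each in its own medium. Epoxide 3 is carbonylated once with [(salph)Al(THF)2][Co(CO)4] in 1,2-dimethoxyethane at 50 °C under CO (60 bar). Beta-lactone 5 is isolated and freed from any ketone by chromatography. It is then carbonylated with the same ion pair in toluene at 90 °C under CO (15 bar), where the absence of epoxide and of donor solvent should allow the SN2 lactone opening and closure to 6. This fallback forms no compound beyond those already listed (F0).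

Step 4. Methanol may discriminate poorly between the two anhydride carbonyls, and attack at the hindered one would deliver the regioisomeric half-ester, which step 5 converts into the alpha-benzyl lactone. The fallback sets out from 6 and returns at 9, and moves the regiochemical decision from acyl attack to alcohol oxidation. LiAlH4 in THF reduces both carbonyls to (R)-2-(3,4-dimethoxybenzyl)butane-1,4-diol F1. Fétizon oxidation (Ag2CO3 on Celite, toluene, reflux) should oxidise the unbranched, less hindered CH2OH first. The aldehyde closes to the lactol (4R)-4-(3,4-dimethoxybenzyl)tetrahydrofuran-2-ol F2, which is oxidised further in the same flask to 9.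

Step 7. The electron-rich bromide 11 may self-condense, and proton exchange between product and enolate may cause bis-alkylation and return of 9. The fallback sets out from 9 and 10 and returns at 14, replacing the SN2 alkylation by an aldol addition and a reductive removal of the carbinol oxygen. MnO2 in CH2Cl2 oxidises 10 to 3,4-bis(benzyloxy)benzaldehyde F3. Enolate 12, generated from 9 as in step 7, adds to F3 at −78 °C anti to the C4 substituent. This gives the trans aldol adduct (3S,4R)-3-{[3,4-bis(benzyloxy)phenyl](hydroxy)methyl}-4-(3,4-dimethoxybenzyl)dihydrofuran-2(3H)-one F4 as a mixture of carbinol epimers. Hydrogenolysis (H2, Pd/C, AcOH, catalytic HClO4) should then remove the benzylic hydroxyl and both benzyl ethers in one operation, giving 14 directly.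

**Further compounds**

F0 | step 3 | none | none
F1 | step 4 | (R)-2-(3,4-dimethoxybenzyl)butane-1,4-diol | OC[C@H](Cc1ccc(OC)c(OC)c1)CCO
F2 | step 4 | (4R)-4-(3,4-dimethoxybenzyl)tetrahydrofuran-2-ol (lactol, anomer mixture) | COc1ccc(C[C@H]2COC(O)C2)cc1OC
F3 | step 7 | 3,4-bis(benzyloxy)benzaldehyde | O=Cc1ccc(OCc2ccccc2)c(OCc2ccccc2)c1
F4 | step 7 | (3S,4R)-3-{[3,4-bis(benzyloxy)phenyl](hydroxy)methyl}-4-(3,4-dimethoxybenzyl)dihydrofuran-2(3H)-one (carbinol epimers) | COc1ccc(C[C@H]2COC(=O)[C@@H]2C(O)c2ccc(OCc3ccccc3)c(OCc3ccccc3)c2)cc1OC
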